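**Retrosynthetic overview**

1. The target is a 6,7-dihydro-5H-cyclopenta[c]pyridine. The strategy rests on one feature: C5 (the carbinol carrying CO2Me) sits on C4a, the carbon of pyridine ring A para to N2, and is joined through C6 and the C7 carbonyl to C7a, so a C5 nucleophile hung on C7 can reach C4a of an N-activated ring A.
2. Ring B (C4a, C5, C6, C7, C7a) is closed last through the C4a–C5 bond. The silyl ketene acetal of the α-silyloxy ester adds to the N-triflylpyridinium and triflinate is then lost. O6 is a silyl ether during the closure and is acetylated afterwards, and O5 is desilylated at the end.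
3. The open-chain 3-pyridyl ketone comes from C7–C7a (pyridylmagnesium reagent on a dioxolanone carbonyl) and C5–C6 (aldol of the (R)-lactic acid dioxolanone enolate with methyl glyoxylate, which fixes C6).
4. Ring A is bought as 2,5-dibromopyridine. The (1E,3E,5S)-dienyl chain is attached at C3 by Suzuki coupling of a boronate built from (S)-2-methylbutan-1-ol.

Key step: step 9

Remark: methyl glyoxylate is used as the freshly distilled monomer, and compounds 3, 5 and 11 are taken as commercial reagents.

**Route**

Step 1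
Reactants: 1 (S)-2-methylbutan-1-ol
Product: 2 (S)-2-methylbutanal
Conditions: TEMPO (cat.), KBr (cat.), NaOCl, NaHCO3, CH2Cl2/H2O, 0 °C
Reagents that add atoms: none
Why: Anelli oxidation (oxoammonium as the oxidant) stops at the aldehyde, and the cold, buffered two-phase medium should leave the α-stereocentre untouched.

Step 2
Reactants: 2 (S)-2-methylbutanal; 3 2-(triphenylphosphoranylidene)propanal
Product: 4 (2E,4S)-2,4-dimethylhex-2-enal
Conditions: toluene, 90 °C
Reagents that add atoms: none
Why: Wittig olefination with a formyl-stabilised ylide should give the (E)-trisubstituted enal under neutral conditions that spare the α-stereocentre, and the product enal is too unreactive to be homologated a second time.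

Step 3
Reactants: 4 (2E,4S)-2,4-dimethylhex-2-enal; 5 2-(dichloromethyl)-4,4,5,5-tetramethyl-1,3,2-dioxaborolane
Product: 7 2-[(1E,3E,5S)-3,5-dimethylhepta-1,3-dien-1-yl]-4,4,5,5-tetramethyl-1,3,2-dioxaborolane, via geminal dichromium boronate 6 (not isolated)
Conditions: CrCl2 (excess), LiI, THF, rt
Reagents that add atoms: none
Why: Takai–Utimoto boryl olefination: divalent chromium reduces 5 to the geminal dichromium species 6, which adds to the aldehyde and eliminates anti, so the new alkenyl boronate should be (E) and the existing double bond is not touched.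

Step 4
Reactants: 7 dienyl pinacol boronate; 8 2,5-dibromopyridine
Product: 9 5-bromo-2-[(1E,3E,5S)-3,5-dimethylhepta-1,3-dien-1-yl]pyridine
Conditions: Pd(PPh3)4 (cat.), K2CO3, 1,4-dioxane/H2O, 80 °C
Reagents that add atoms: none
Why: Suzuki–Miyaura coupling in which zerovalent palladium inserts faster into the C2–Br bond next to nitrogen than into C5–Br, with retention of the diene geometry.

Step 5
Reactants: 10 (R)-lactic acid; 11 pivaldehyde
Product: 12 (2R,5R)-2-tert-butyl-5-methyl-1,3-dioxolan-4-one (cis)
Conditions: TsOH·H2O (cat.), H2SO4 (cat.), pentane, reflux (Dean–Stark); crystallisation from pentane, −78 °C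
Reagents that add atoms: none
Why: Acid-catalysed acetalisation in which the acetal carbon forms under thermodynamic control mainly cis to the methyl group, and the cis isomer should be purified by low-temperature crystallisation.

Step 6
Reactants: 12 (2R,5R)-2-tert-butyl-5-methyl-1,3-dioxolan-4-one; 13 methyl glyoxylate
Product: 15 methyl 2-[(2R,4S)-2-tert-butyl-4-methyl-5-oxo-1,3-dioxolan-4-yl]-2-hydroxyacetate as both carbinol epimers, via lithium enolate 14 (not isolated)
Conditions: LiN(iPr)2, THF, −78 °C; 13, −78 °C; AcOH quench at −78 °C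
Reagents that add atoms: none
Why: Aldol addition under self-regeneration of stereocentres: enolate 14 is attacked on the face anti to the tert-butyl group, so the future C6 is set as (S) with net retention of the lactate configuration, while the carbinol carbon (future C5) may form as both epimers because it is planarised in step 9.

Step 7
Reactants: 15 aldol adduct
Product: 16 methyl 2-[(2R,4S)-2-tert-butyl-4-methyl-5-oxo-1,3-dioxolan-4-yl]-2-(triethylsilyloxy)acetate (both epimers)
Conditions: Et3SiOTf, 2,6-lutidine, CH2Cl2, −78 → 0 °C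
Reagents that add atoms: triethylsilyl trifluoromethanesulfonate, CC[Si](CC)(CC)OS(=O)(=O)C(F)(F)F
Why: Silylation of a hindered secondary alcohol with a silyl triflate and a hindered pyridine base proceeds at low temperature and leaves the lactone acetal and the ester intact.

Step 8
Reactants: 9 5-bromo-2-dienylpyridine; 16 silylated dioxolanone
Product: 19 methyl (3S)-4-{6-[(1E,3E,5S)-3,5-dimethylhepta-1,3-dien-1-yl]pyridin-3-yl}-3-hydroxy-3-methyl-4-oxo-2-(triethylsilyloxy)butanoate (both C2 epimers), via pyridylmagnesium chloride 17 (not isolated), via magnesium hemiketal alkoxide 18 (not isolated)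
Conditions: 9, iPrMgCl·LiCl, THF, 0 °C → rt; added slowly to 16, THF, −40 °C; sat. aq. NH4Cl
Reagents that add atoms: none
Why: Br/Mg exchange followed by nucleophilic acyl substitution: the acylal-type lactone carbonyl of 16 is more electrophilic than the hindered acyclic methyl ester, the cyclic hemiketal 18 should hold until the quench and so stop a second addition, and its collapse gives the ketone and pivaldehyde without touching C6.

Step 9
Reactants: 19 open-chain hydroxy ketone
Product: 24 methyl (5R,6S)-3-[(1E,3E,5S)-3,5-dimethylhepta-1,3-dien-1-yl]-6-hydroxy-6-methyl-7-oxo-5-(triethylsilyloxy)-6,7-dihydro-5H-cyclopenta[c]pyridine-5-carboxylate, via ketene acetal 20 (not isolated), via N-triflylpyridinium triflate 21 (not isolated), via N-triflyl dihydropyridine 22 (not isolated), via O6-trimethylsilyl ether 23 (not isolated)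
Conditions: Me3SiOTf, Et3N, CH2Cl2, 0 °C → rt; evaporate, extract into pentane, filter under argon; (CF3SO2)2O, 2,6-di-tert-butyl-4-methylpyridine, CH2Cl2, −78 → −30 °C; DBU, −30 °C → rt; citric acid, MeOH, 0 °C
Reagents that add atoms: none
Why: Proposed new method: Me3SiOTf/Et3N should silylate O6 and soft-enolise the α-silyloxy ester, the only enolisable carbonyl of 19, to ketene acetal 20 with planar C5 (both C5 epimers converge); after removal of the amine, (CF3SO2)2O triflylates N2 (21), the tethered ketene acetal adds to C4a with release of Me3SiOTf to give the N-triflyl 1,4-dihydropyridine 22, DBU removes H-4a with loss of CF3SO2− to restore ring A (23), and citric acid in MeOH cleaves only the tertiary Me3Si ether. The closest known reaction type is the intermolecular C4-selective addition of silyl ketene acetals to N-acyl or N-triflyl pyridinium salts of 3-acylpyridines, with rearomatisation by base-induced loss of triflinate; the intramolecular ring-forming version is not known. Ring B closes in a 5-exo-trig mode on the C4=C4a bond of the pyridinium. The new stereocentre C5 is controlled by C6: 1,3-allylic strain and the inside-alkoxy preference should keep the C6–O bond near the plane of the ketene acetal and turn the C6 methyl to the Et3SiO side, so that C4a bonds to the face that leaves CO2Me cis to O6 and the two silyloxy groups trans, which is (5R). The step needs attack at C4a and not at C1, which should be secured by the soft nucleophile meeting the largest LUMO coefficient para to N2 and by the bulky N-SO2CF3 group that shields C1, while C3 is blocked by the dienyl chain. O6 is carried as a silyl ether and acetylated only in step 10 because an acetate methyl group would compete in the enolisation, and no base is present beside the N-triflylpyridinium because its side-chain C5'–H is acidified.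

Step 10
Reactants: 24 ring-closed tertiary alcohol
Product: 25 methyl (5R,6S)-6-acetoxy-3-[(1E,3E,5S)-3,5-dimethylhepta-1,3-dien-1-yl]-6-methyl-7-oxo-5-(triethylsilyloxy)-6,7-dihydro-5H-cyclopenta[c]pyridine-5-carboxylate
Conditions: Ac2O, DMAP, Et3N, CH2Cl2, rt → 40 °C
Reagents that add atoms: acetic anhydride, CC(=O)OC(C)=O
Why: DMAP-catalysed acylation (Steglich-type) of the only free hydroxyl, a tertiary α-ketol carrying a methyl group, should give the acetate without affecting any stereocentre.

Step 11
Reactants: 25 O5-triethylsilyl ether of the target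
Product: 26 methyl (5R,6S)-6-acetoxy-3-[(1E,3E,5S)-3,5-dimethylhepta-1,3-dien-1-yl]-5-hydroxy-6-methyl-7-oxo-6,7-dihydro-5H-cyclopenta[c]pyridine-5-carboxylate (CNP0483502.1)
Conditions: HF·pyridine, pyridine, THF, 0 °C → rt
Reagents that add atoms: none
Why: Fluoride-induced cleavage of the Si–O bond by buffered HF·pyridine leaves the acetate, the ester and the diene alone, and the trans arrangement of O5 and O6 on the five-membered ring should prevent acetyl migration.

**Compound list**

1 | (S)-2-methylbutan-1-ol | CC[C@H](C)CO | starting material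
2 | (S)-2-methylbutanal | CC[C@H](C)C=O | intermediate
3 | 2-(triphenylphosphoranylidene)propanal | CC(C=O)=P(c1ccccc1)(c1ccccc1)c1ccccc1 | starting material
4 | (2E,4S)-2,4-dimethylhex-2-enal | CC[C@H](C)/C=C(C)/C=O | intermediate
5 | 2-(dichloromethyl)-4,4,5,5-tetramethyl-1,3,2-dioxaborolane | ClC(Cl)B1OC(C)(C)C(C)(C)O1 | starting material
6 | geminal dichromium boronate from 5 (trivalent chromium, not isolated) | Cl[Cr](Cl)C([Cr](Cl)Cl)B1OC(C)(C)C(C)(C)O1 | intermediate
7 | 2-[(1E,3E,5S)-3,5-dimethylhepta-1,3-dien-1-yl]-4,4,5,5-tetramethyl-1,3,2-dioxaborolane | CC[C@H](C)/C=C(C)/C=C/B1OC(C)(C)C(C)(C)O1 | intermediate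
8 | 2,5-dibromopyridine | Brc1ccc(Br)nc1 | starting material
9 | 5-bromo-2-[(1E,3E,5S)-3,5-dimethylhepta-1,3-dien-1-yl]pyridine | CC[C@H](C)/C=C(C)/C=C/c1ccc(Br)cn1 | intermediate
10 | (R)-lactic acid | C[C@@H](O)C(=O)O | starting material
11 | pivaldehyde (2,2-dimethylpropanal) | CC(C)(C)C=O | starting material
12 | (2R,5R)-2-tert-butyl-5-methyl-1,3-dioxolan-4-one (cis) | C[C@H]1O[C@@H](C(C)(C)C)OC1=O | intermediate
13 | methyl glyoxylate | COC(=O)C=O | starting material
14 | lithium enolate of 12, (2R)-configured acetal (not isolated) | CC1=C(O[Li])O[C@H](C(C)(C)C)O1 | intermediate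
15 | methyl 2-[(2R,4S)-2-tert-butyl-4-methyl-5-oxo-1,3-dioxolan-4-yl]-2-hydroxyacetate, both carbinol epimers | C[C@@]1(C(O)C(=O)OC)O[C@@H](C(C)(C)C)OC1=O | intermediate
16 | methyl 2-[(2R,4S)-2-tert-butyl-4-methyl-5-oxo-1,3-dioxolan-4-yl]-2-(triethylsilyloxy)acetate, both epimers | C[C@@]1(C(O[Si](CC)(CC)CC)C(=O)OC)O[C@@H](C(C)(C)C)OC1=O | intermediate
17 | {6-[(1E,3E,5S)-3,5-dimethylhepta-1,3-dien-1-yl]pyridin-3-yl}magnesium chloride, LiCl complex (not isolated) | CC[C@H](C)/C=C(C)/C=C/c1ccc([Mg]Cl)cn1 | intermediate
18 | chloromagnesium alkoxide of the cyclic hemiketal from 16 and 17 (not isolated) | CC[C@H](C)/C=C(C)/C=C/c1ccc(cn1)C2(O[Mg]Cl)O[C@H](C(C)(C)C)O[C@@]2(C)C(O[Si](CC)(CC)CC)C(=O)OC | intermediate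
19 | methyl (3S)-4-{6-[(1E,3E,5S)-3,5-dimethylhepta-1,3-dien-1-yl]pyridin-3-yl}-3-hydroxy-3-methyl-4-oxo-2-(triethylsilyloxy)butanoate, both C2 epimers (key-step precursor) | CC[C@H](C)/C=C(C)/C=C/c1ccc(cn1)C(=O)[C@@](C)(O)C(O[Si](CC)(CC)CC)C(=O)OC | intermediate
20 | O6-trimethylsilyl ether of 19 as its methyl trimethylsilyl ketene acetal, either double-bond geometry (not isolated) | CC[C@H](C)/C=C(C)/C=C/c1ccc(cn1)C(=O)[C@@](C)(O[Si](C)(C)C)C(O[Si](CC)(CC)CC)=C(OC)O[Si](C)(C)C | intermediate
21 | N-triflylpyridinium triflate of 20 (not isolated) | CC[C@H](C)/C=C(C)/C=C/c1ccc(c[n+]1S(=O)(=O)C(F)(F)F)C(=O)[C@@](C)(O[Si](C)(C)C)C(O[Si](CC)(CC)CC)=C(OC)O[Si](C)(C)C.[O-]S(=O)(=O)C(F)(F)F | intermediate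
22 | N2-triflyl-2,4a-dihydro form of the ring-closed O6-trimethylsilyl, O5-triethylsilyl compound (not isolated) | CC[C@H](C)/C=C(C)/C=C/C1=CC2C(=CN1S(=O)(=O)C(F)(F)F)C(=O)[C@@](C)(O[Si](C)(C)C)[C@@]2(O[Si](CC)(CC)CC)C(=O)OC | intermediate
23 | methyl (5R,6S)-3-[(1E,3E,5S)-3,5-dimethylhepta-1,3-dien-1-yl]-6-methyl-7-oxo-5-(triethylsilyloxy)-6-(trimethylsilyloxy)-6,7-dihydro-5H-cyclopenta[c]pyridine-5-carboxylate (not isolated) | CC[C@H](C)/C=C(C)/C=C/c1cc2c(cn1)C(=O)[C@@](C)(O[Si](C)(C)C)[C@@]2(O[Si](CC)(CC)CC)C(=O)OC | intermediate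
24 | methyl (5R,6S)-3-[(1E,3E,5S)-3,5-dimethylhepta-1,3-dien-1-yl]-6-hydroxy-6-methyl-7-oxo-5-(triethylsilyloxy)-6,7-dihydro-5H-cyclopenta[c]pyridine-5-carboxylate (key-step product) | CC[C@H](C)/C=C(C)/C=C/c1cc2c(cn1)C(=O)[C@@](C)(O)[C@@]2(O[Si](CC)(CC)CC)C(=O)OC | intermediate
25 | methyl (5R,6S)-6-acetoxy-3-[(1E,3E,5S)-3,5-dimethylhepta-1,3-dien-1-yl]-6-methyl-7-oxo-5-(triethylsilyloxy)-6,7-dihydro-5H-cyclopenta[c]pyridine-5-carboxylate (O5-triethylsilyl ether of the target) | CC[C@H](C)/C=C(C)/C=C/c1cc2c(cn1)C(=O)[C@@](C)(OC(C)=O)[C@@]2(O[Si](CC)(CC)CC)C(=O)OC | intermediate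
26 | methyl (5R,6S)-6-acetoxy-3-[(1E,3E,5S)-3,5-dimethylhepta-1,3-dien-1-yl]-5-hydroxy-6-methyl-7-oxo-6,7-dihydro-5H-cyclopenta[c]pyridine-5-carboxylate | CC[C@H](C)/C=C(C)/C=C/c1cc2c(cn1)C(=O)[C@@](C)(OC(C)=O)[C@@]2(O)C(=O)OC | target

**Step count**

Total: 11 steps. Longest linear sequence: 8 steps (steps 1–4 and 8–11, from (S)-2-methylbutan-1-ol).

**Steps most likely to fail**

Step 9 (proposed new method). Several things may go wrong:
- Soft enolisation of the hindered C5–H may be slow.
- (CF3SO2)2O may sulfonylate the ketene acetal carbon instead of N2.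
- The nucleophile may add at C1.
- The C5 face may be chosen poorly.

The fallback makes the same C4a–C5 bond by addition–elimination, which is known chemistry. Setting out from 9, LiN(iPr)2 at −78 °C should lithiate the position ortho to bromine, and C2Cl6 should give 5-bromo-4-chloro-2-[(1E,3E,5S)-3,5-dimethylhepta-1,3-dien-1-yl]pyridine F1. Br/Mg exchange of the bromine only (iPrMgCl·LiCl) and addition to 16 as in step 8 should give methyl (3S)-4-{4-chloro-6-[(1E,3E,5S)-3,5-dimethylhepta-1,3-dien-1-yl]pyridin-3-yl}-3-hydroxy-3-methyl-4-oxo-2-(triethylsilyloxy)butanoate F2. Me3SiCl and imidazole should convert it into its O3-trimethylsilyl ether F3. KN(SiMe3)2 in THF at −78 → 0 °C should then form the ester enolate, which displaces chloride at the carbon para to nitrogen and ortho to the acyl group in an intramolecular SNAr reaction to give 23. The citric acid methanolysis brings the route back at 24.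

Step 8. Acyl substitution at the methyl ester may compete with that at the dioxolanone carbonyl, and early collapse of the hemiketal may allow a second addition. The fallback sets out from 16. LiSEt in THF at 0 °C should open only the acylal-type lactone, because thiolysis of the methyl ester is uphill and reversible, and with loss of pivaldehyde give S-ethyl (2S)-2-hydroxy-4-methoxy-2-methyl-4-oxo-3-(triethylsilyloxy)butanethioate F4. Fukuyama coupling of F4 with {6-[(1E,3E,5S)-3,5-dimethylhepta-1,3-dien-1-yl]pyridin-3-yl}zinc chloride F5 (from 17 and ZnCl2, in excess because the free hydroxyl takes one equivalent) under PdCl2(PPh3)2 catalysis in THF/toluene at rt should give the ketone chemoselectively. The route is rejoined at 19.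

Step 10. Acylation of the hindered tertiary hydroxyl next to the fully substituted C5 may be sluggish, and forcing basic conditions may cleave the C5–C6 bond by retro-aldol reaction. The fallback sets out from 24. HF·pyridine should first remove the silyl group to give methyl (5R,6S)-3-[(1E,3E,5S)-3,5-dimethylhepta-1,3-dien-1-yl]-5,6-dihydroxy-6-methyl-7-oxo-6,7-dihydro-5H-cyclopenta[c]pyridine-5-carboxylate F6. One equivalent of Ac2O with catalytic DMAP in pyridine at 0 °C should then acetylate O6, which is flanked only by a methyl group, in preference to O5, which is flanked by the ester and ring A and is the weaker nucleophile. The route is rejoined at 26.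

**Further compounds**

F1 | step 9 | 5-bromo-4-chloro-2-[(1E,3E,5S)-3,5-dimethylhepta-1,3-dien-1-yl]pyridine | CC[C@H](C)/C=C(C)/C=C/c1cc(Cl)c(Br)cn1
F2 | step 9 | methyl (3S)-4-{4-chloro-6-[(1E,3E,5S)-3,5-dimethylhepta-1,3-dien-1-yl]pyridin-3-yl}-3-hydroxy-3-methyl-4-oxo-2-(triethylsilyloxy)butanoate | CC[C@H](C)/C=C(C)/C=C/c1cc(Cl)c(cn1)C(=O)[C@@](C)(O)C(O[Si](CC)(CC)CC)C(=O)OC
F3 | step 9 | O3-trimethylsilyl ether of F2 | CC[C@H](C)/C=C(C)/C=C/c1cc(Cl)c(cn1)C(=O)[C@@](C)(O[Si](C)(C)C)C(O[Si](CC)(CC)CC)C(=O)OC
F4 | step 8 | S-ethyl (2S)-2-hydroxy-4-methoxy-2-methyl-4-oxo-3-(triethylsilyloxy)butanethioate | CCSC(=O)[C@@](C)(O)C(O[Si](CC)(CC)CC)C(=O)OC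
F5 | step 8 | {6-[(1E,3E,5S)-3,5-dimethylhepta-1,3-dien-1-yl]pyridin-3-yl}zinc chloride | CC[C@H](C)/C=C(C)/C=C/c1ccc([Zn]Cl)cn1
F6 | step 10 | methyl (5R,6S)-3-[(1E,3E,5S)-3,5-dimethylhepta-1,3-dien-1-yl]-5,6-dihydroxy-6-methyl-7-oxo-6,7-dihydro-5H-cyclopenta[c]pyridine-5-carboxylate | CC[C@H](C)/C=C(C)/C=C/c1cc2c(cn1)C(=O)[C@@](C)(O)[C@@]2(O)C(=O)OC
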